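## Retrosynthetic overview

1. Target 22 ⇐ ketone 20: methylene transfer to C8, oxirane closed by intramolecular C–O bond formation (last ring).
2. 20 ⇐ alkylidene lactone 19: key C13–O spiro-etherification by the 9α-OH (new cobalt-hydride method, sets C13); 19 ⇐ 17 + α-methylene-γ-butyrolactone 18 (cross-metathesis).
3. 17 ⇐ enone acid 16 by oxa-Michael lactonisation (C6–O); enone from Stork–Danheiser transposition of vinylogous ester 11; C9 carbinol by allylation of 9.
4. 9 ⇐ quinone 7 (ring B, brings the oxygens at C6, C8, C9) + (Z)-dienyl ether 5 (C1–C4, C18, C19) by enantioselective Diels–Alder reaction (ring A).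
5. Ring order: B (quinone) → A (cycloaddition) → 19,6-lactone → spiro-oxolane (butyrolactone arrives pre-formed) → oxirane.

Convention: labdane locants are used for all intermediates (C4 carries Me-18 and C19, C10 carries Me-20, ring B = C5–C10); β is the face of the C10 methyl.

Assumption: the (R)-oxazaborolidinium cation (step 4) and the (R,R)-cobalt salen complex (step 10) induce the sense drawn; if a first run shows the opposite, the mirror-image catalyst is used and nothing else changes.

## Route

Step 1
Reactants: 1 prop-2-yn-1-ol; 2 bromoethene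
Product: 4 (2Z)-2-methylpenta-2,4-dien-1-ol, via alkenylmagnesium alkoxide 3 (not isolated)
Conditions: MeMgBr (2.5 equiv), CuI (10 mol%), THF, −10 °C to rt; then 2, Pd(PPh3)4 (3 mol%), rt; aq NH4Cl
Reagents that add atoms: methylmagnesium bromide C[Mg]Br
Why: copper-catalysed anti-carbomagnesiation of the propargylic alkoxide (chelate control puts Me on C2 and Mg on C3 cis to CH2O) followed by Kumada coupling with retention gives the diene whose CH2OH is cis to the vinyl group.

Step 2
Reactants: 4 (2Z)-2-methylpenta-2,4-dien-1-ol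
Product: 5 tert-butyldimethylsilyl (2Z)-2-methylpenta-2,4-dien-1-yl ether
Conditions: TBSCl, imidazole, CH2Cl2, 0 °C to rt
Reagents that add atoms: tert-butyldimethylsilyl chloride CC(C)(C)[Si](C)(C)Cl
Why: standard silylation of a primary alcohol, needed so that the diene tolerates the Lewis-acid catalyst of step 4.

Step 3
Reactants: 6 2-methoxy-6-methylphenol
Product: 7 2-methoxy-6-methyl-1,4-benzoquinone
Conditions: O2 (1 atm), Co(salen) [N,N′-bis(salicylidene)ethylenediaminocobalt] (5 mol%), DMF, rt
Reagents that add atoms: dioxygen O=O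
Why: cobalt–salen aerobic para-oxidation of a 2,6-disubstituted phenol with a free para position gives the p-benzoquinone.

Step 4
Reactants: 5 tert-butyldimethylsilyl (2Z)-2-methylpenta-2,4-dien-1-yl ether; 7 2-methoxy-6-methyl-1,4-benzoquinone
Product: 8 19-(tert-butyldimethylsilyloxy)-8-methoxy-11,12,13,14,15,16,17-heptanor-5β-labda-2,7-diene-6,9-dione
Conditions: (R)-o-tolyl-oxazaborolidine·Tf2NH (20 mol%), CH2Cl2, −78 to −30 °C
Reagents that add atoms: none
Why: cationic-oxazaborolidine-catalysed endo Diels–Alder reaction in which the catalyst binds the more basic vinylogous-ester carbonyl (C6=O) and activates the methyl-bearing double bond, so the diene CH2 terminus bonds to C10 and the substituted terminus to C5; the endo transition state places the inside (Z) CH2OTBS group cis to the angular methyl (C19 β, Me-18 α), the ring fusion is cis (5β-H), and the catalyst fixes the absolute sense.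

Step 5
Reactants: 8 19-(tert-butyldimethylsilyloxy)-8-methoxy-11,12,13,14,15,16,17-heptanor-5β-labda-2,7-diene-6,9-dione
Product: 9 19-(tert-butyldimethylsilyloxy)-8-methoxy-11,12,13,14,15,16,17-heptanor-5β-labd-7-ene-6,9-dione
Conditions: H2 (3 atm), RhCl(PPh3)3 (5 mol%), benzene–EtOH, rt
Reagents that add atoms: none
Why: homogeneous rhodium hydrogenation reduces only the isolated cis-disubstituted ring A olefin, the trisubstituted push–pull enedione C=C being inert; no stereocentre is formed.

Step 6
Reactants: 9 19-(tert-butyldimethylsilyloxy)-8-methoxy-11,12,13,14,15,16,17-heptanor-5β-labd-7-ene-6,9-dione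
Product: 11 19-(tert-butyldimethylsilyloxy)-9α-hydroxy-8-methoxy-14,15,16,17-tetranorlabda-7,12-dien-6-one, via 5β-epimer 10 (not isolated)
Conditions: allylMgBr (1.2 equiv), THF, −78 °C; MeOH quench; then NaOMe (0.3 equiv), MeOH, rt
Reagents that add atoms: allylmagnesium bromide C=CC[Mg]Br
Why: Grignard 1,2-addition goes to the C9 carbonyl because C6=O is a deactivated vinylogous ester, and it comes from the convex face of the cis-fused bicycle (syn to the angular H and Me, away from ring A), giving 9α-OH and 9β-allyl; methoxide then epimerises C5 through the C6 enolate to the more stable trans-fused 5α-H isomer.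

Step 7
Reactants: 11 19-(tert-butyldimethylsilyloxy)-9α-hydroxy-8-methoxy-14,15,16,17-tetranorlabda-7,12-dien-6-one
Product: 13 19-(tert-butyldimethylsilyloxy)-9α-hydroxy-14,15,16,17-tetranorlabda-6,12-dien-8-one, via allylic alcohol 12 (not isolated)
Conditions: LiAlH4, THF, −20 °C; then 5% aq oxalic acid, THF, 0 °C to rt
Reagents that add atoms: water O
Why: Stork–Danheiser transposition, in which 1,2-reduction of the vinylogous ester and mild acid hydrolysis with allylic shift unmask the C8 ketone and move the olefin to C6=C7; the C6 carbinol centre is destroyed and the silyl ether survives the brief mild acid.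

Step 8
Reactants: 13 19-(tert-butyldimethylsilyloxy)-9α-hydroxy-14,15,16,17-tetranorlabda-6,12-dien-8-one
Product: 17 9α-hydroxy-8-oxo-14,15,16,17-tetranorlabd-12-en-19,6β-olide, via primary alcohol 14 (not isolated), via aldehyde 15 (not isolated), via enone acid 16 (not isolated)
Conditions: CrO3, H2SO4, acetone–H2O, 0 °C to rt; iPrOH; then TsOH (5 mol%), CH2Cl2, rt
Reagents that add atoms: water O
Why: acidic chromium trioxide cleaves the primary silyl ether and oxidises C19 to the acid (tertiary carbinol and olefins are inert), and the axial 4β-carboxyl then adds to the enone (oxa-Michael lactonisation), its tether allowing only β-face delivery so that the 6β C–O bond is set.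

Step 9
Reactants: 17 9α-hydroxy-8-oxo-14,15,16,17-tetranorlabd-12-en-19,6β-olide; 18 α-methylene-γ-butyrolactone
Product: 19 (12E)-9α-hydroxy-8-oxo-17-norlabd-12-ene-19,6β:16,15-diolide
Conditions: 18 (4 equiv), second-generation Hoveyda–Grubbs catalyst RuCl2(H2IMes)(=CH-C6H4-2-OiPr) (5 mol%), 2,6-dichloro-1,4-benzoquinone (10 mol%), CH2Cl2, 40 °C
Reagents that add atoms: none
Why: olefin cross-metathesis of the terminal allyl group with excess 1,1-disubstituted acrylate-type partner gives the (E)-α-alkylidene lactone, the quinone additive suppressing olefin migration.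

Step 10
Reactants: 19 (12E)-9α-hydroxy-8-oxo-17-norlabd-12-ene-19,6β:16,15-diolide
Product: 20 (13R)-9α,13-epoxy-8-oxo-17-norlabdane-19,6β:16,15-diolide
Conditions: (R,R)-N,N′-bis(3,5-di-tert-butylsalicylidene)-1,2-cyclohexanediaminocobalt (5 mol%), N-fluoro-2,4,6-trimethylpyridinium triflate (1.3 equiv), PhSiH3 (1.3 equiv), PhCF3, 0 °C
Reagents that add atoms: none
Why: Proposed new method: α-selective (anti-Michael) hydroalkoxylation of an α-alkylidene lactone by a tertiary alcohol, in which the trivalent cobalt hydride (from the fluoro-cobalt species and silane) transfers H• to C12 to give the tertiary α-lactonyl radical at C13, the chiral divalent cobalt salen captures it face-selectively, oxidation gives a tetravalent alkylcobalt, and the tethered 9α-OH displaces cobalt with inversion in a 5-exo-tet closure, forming the C13–O bond and oxolane and setting C13 under catalyst control; the closest known reactions are cobalt-salen/N-fluoropyridinium/silane radical-polar-crossover hydroalkoxylation of unactivated olefins (including enantioselective versions) and Mukaiyama-type α-hydroxylation of unsaturated esters, neither shown for C–O ring closure at the α-carbon of an unsaturated lactone.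

Step 11
Reactants: 20 (13R)-9α,13-epoxy-8-oxo-17-norlabdane-19,6β:16,15-diolide
Product: 22 (13R)-8β,17:9α,13-diepoxylabdane-19,6β:16,15-diolide, via chlorohydrin alkoxide 21 (not isolated)
Conditions: ClCH2I (1.5 equiv), MeLi·LiBr (1.4 equiv), THF, −78 °C; then to rt
Reagents that add atoms: chloroiodomethane ClCI
Why: chloromethyllithium, made in situ by iodine–lithium exchange, adds to the ketone faster than it enolises it or attacks the lactones, along the equatorial α-trajectory because the axial β-approach is blocked by the syn-axial C10 methyl and C6–O bond; the resulting 8β-alkoxide closes onto CH2Cl (Williamson-type 3-exo-tet) to give the 8β,17-oxirane.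

## Compound list

1 | prop-2-yn-1-ol (propargyl alcohol) | C#CCO | starting material
2 | bromoethene (vinyl bromide) | C=CBr | starting material
3 | bromomagnesium (2Z)-3-(bromomagnesio)-2-methylprop-2-en-1-olate (Mg on C3 cis to CH2O) | Br[Mg]/C=C(/C)CO[Mg]Br | intermediate
4 | (2Z)-2-methylpenta-2,4-dien-1-ol (CH2OH cis to vinyl) | C=C/C=C(/C)CO | intermediate
5 | tert-butyldimethylsilyl (2Z)-2-methylpenta-2,4-dien-1-yl ether | C=C/C=C(/C)CO[Si](C)(C)C(C)(C)C | intermediate
6 | 2-methoxy-6-methylphenol | COc1cccc(C)c1O | starting material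
7 | 2-methoxy-6-methyl-1,4-benzoquinone | COC1=CC(=O)C=C(C)C1=O | intermediate
8 | 19-(tert-butyldimethylsilyloxy)-8-methoxy-11,12,13,14,15,16,17-heptanor-5β-labda-2,7-diene-6,9-dione (cis-fused; 4α-Me, 4β-CH2OTBS, 10β-Me) | C[C@]12CC=C[C@](C)(CO[Si](C)(C)C(C)(C)C)[C@H]1C(=O)C=C(OC)C2=O | intermediate
9 | 19-(tert-butyldimethylsilyloxy)-8-methoxy-11,12,13,14,15,16,17-heptanor-5β-labd-7-ene-6,9-dione | C[C@]12CCC[C@](C)(CO[Si](C)(C)C(C)(C)C)[C@H]1C(=O)C=C(OC)C2=O | intermediate
10 | 19-(tert-butyldimethylsilyloxy)-9α-hydroxy-8-methoxy-14,15,16,17-tetranor-5β-labda-7,12-dien-6-one (cis-fused, 9β-allyl) | C[C@]12CCC[C@](C)(CO[Si](C)(C)C(C)(C)C)[C@H]1C(=O)C=C(OC)[C@]2(O)CC=C | intermediate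
11 | 19-(tert-butyldimethylsilyloxy)-9α-hydroxy-8-methoxy-14,15,16,17-tetranorlabda-7,12-dien-6-one (trans-fused, 5α-H, 9β-allyl) | C[C@]12CCC[C@](C)(CO[Si](C)(C)C(C)(C)C)[C@@H]1C(=O)C=C(OC)[C@]2(O)CC=C | intermediate
12 | 19-(tert-butyldimethylsilyloxy)-8-methoxy-14,15,16,17-tetranorlabda-7,12-diene-6β,9α-diol | C[C@]12CCC[C@](C)(CO[Si](C)(C)C(C)(C)C)[C@@H]1[C@H](O)C=C(OC)[C@]2(O)CC=C | intermediate
13 | 19-(tert-butyldimethylsilyloxy)-9α-hydroxy-14,15,16,17-tetranorlabda-6,12-dien-8-one | C[C@]12CCC[C@](C)(CO[Si](C)(C)C(C)(C)C)[C@@H]1C=CC(=O)[C@]2(O)CC=C | intermediate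
14 | 9α,19-dihydroxy-14,15,16,17-tetranorlabda-6,12-dien-8-one | C[C@]12CCC[C@](C)(CO)[C@@H]1C=CC(=O)[C@]2(O)CC=C | intermediate
15 | 9α-hydroxy-8-oxo-14,15,16,17-tetranorlabda-6,12-dien-19-al | C[C@]12CCC[C@](C)(C=O)[C@@H]1C=CC(=O)[C@]2(O)CC=C | intermediate
16 | 9α-hydroxy-8-oxo-14,15,16,17-tetranorlabda-6,12-dien-19-oic acid | C[C@]12CCC[C@](C)(C(=O)O)[C@@H]1C=CC(=O)[C@]2(O)CC=C | intermediate
17 | 9α-hydroxy-8-oxo-14,15,16,17-tetranorlabd-12-en-19,6β-olide | C[C@]12CCC[C@](C)(C(=O)O3)[C@@H]1[C@H]3CC(=O)[C@]2(O)CC=C | intermediate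
18 | α-methylene-γ-butyrolactone (3-methylideneoxolan-2-one) | C=C1CCOC1=O | starting material
19 | (12E)-9α-hydroxy-8-oxo-17-norlabd-12-ene-19,6β:16,15-diolide | C[C@]12CCC[C@](C)(C(=O)O3)[C@@H]1[C@H]3CC(=O)[C@]2(O)C/C=C4\CCOC4=O | intermediate
20 | (13R)-9α,13-epoxy-8-oxo-17-norlabdane-19,6β:16,15-diolide | C[C@]12CCC[C@](C)(C(=O)O3)[C@@H]1[C@H]3CC(=O)[C@]25CC[C@]4(CCOC4=O)O5 | intermediate
21 | lithium alkoxide of (13R)-17-chloro-9α,13-epoxy-8β-hydroxylabdane-19,6β:16,15-diolide | C[C@]12CCC[C@](C)(C(=O)O3)[C@@H]1[C@H]3C[C@@](O[Li])(CCl)[C@]25CC[C@]4(CCOC4=O)O5 | intermediate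
22 | (13R)-8β,17:9α,13-diepoxylabdane-19,6β:16,15-diolide (CNP0105047.2) | C[C@@]12CCC[C@]3(C)C(=O)O[C@H](C[C@@]4(CO4)[C@]14CC[C@]1(CCOC1=O)O4)[C@H]23 | target

## Step count and risks

Total step count: 11. Longest linear sequence: 10 steps (1, 2, 4–11); step 3 is a one-step side branch.

Steps most likely to fail:

Step 4 (cycloaddition). The diene carries a cis (inside) CH2OTBS group at the reacting terminus, so it reaches the s-cis form reluctantly, and the bulky chiral cation may give low rate or low ee. The fallback sets out from 5 and 7 and comes back at 9. The cycloaddition is run with SnCl4 (1 equiv, CH2Cl2, −78 °C), a small achiral Lewis acid of the kind that drives cis-substituted dienes onto methylbenzoquinones. This gives the racemate, that is 8 together with its mirror image, the enantiomeric cycloadduct ent-8 F1. Hydrogenation as in step 5 gives 9 together with the enantiomeric dihydro adduct ent-9 F2. The enantiomers are then separated by preparative chiral-phase chromatography, so enantiopurity comes from resolution and not from catalysis.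

Step 6 (allylation and epimerisation). The facial preference of the Grignard reagent on the cis-fused enedione, and its preference for C9 over C6, are argued by analogy and not proven. The fallback sets out from 9 and comes back at 11; it introduces the C9 oxygen last, from the face anti to the angular methyl. Compound 9 is first equilibrated (NaOMe, MeOH) to the trans-fused dione 5-epi-9 F3. Wittig methylenation (Ph3PCH3Br, KN(SiMe3)2, THF) at the more electrophilic C9 carbonyl gives the 9(11)-methylene compound F4. mCPBA epoxidises the exocyclic olefin from the α-face to the 9α,11-epoxide F5. CH2=CHMgBr with CuI (10 mol%) opens the oxirane at C11 to give 11.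

Step 10 (proposed cobalt-hydride spiro-etherification). Capture and oxidation of an electrophilic α-lactonyl radical, and displacement at a tertiary α-carbonyl carbon by a hindered tertiary alcohol, are unproven; simple conjugate reduction may win. The fallback uses known reactions, sets out from 19 and comes back at 20. Conjugate hydrosilylation with [(Ph3P)CuH]6 (5 mol%) and PhMe2SiH (toluene, rt) forms only the lactone enolate equivalent, the silyl ketene acetal F6, and leaves the ketone untouched. Bromination in the same flask with NBS gives the tertiary α-bromo lactone F7 as a C13 epimer mixture. Copper-catalysed etherification of the tertiary α-bromo carbonyl unit by the 9α-OH (CuBr·SMe2 10 mol%, PMDETA, Cs2CO3, toluene, rt) closes the oxolane. This gives 20 together with its (13S)-epimer F8, which is removed by chromatography.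

## Further compounds

F1 | step 4 | ent-8, enantiomer of the cis-fused cycloadduct | C[C@@]12CC=C[C@@](C)(CO[Si](C)(C)C(C)(C)C)[C@@H]1C(=O)C=C(OC)C2=O
F2 | step 4 | ent-9, enantiomer of the dihydro adduct | C[C@@]12CCC[C@@](C)(CO[Si](C)(C)C(C)(C)C)[C@@H]1C(=O)C=C(OC)C2=O
F3 | step 6 | 5-epi-9, 19-(tert-butyldimethylsilyloxy)-8-methoxy-11,12,13,14,15,16,17-heptanorlabd-7-ene-6,9-dione (trans-fused, 5α-H) | C[C@]12CCC[C@](C)(CO[Si](C)(C)C(C)(C)C)[C@@H]1C(=O)C=C(OC)C2=O
F4 | step 6 | 19-(tert-butyldimethylsilyloxy)-8-methoxy-12,13,14,15,16,17-hexanorlabda-7,9(11)-dien-6-one | C[C@]12CCC[C@](C)(CO[Si](C)(C)C(C)(C)C)[C@@H]1C(=O)C=C(OC)C2=C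
F5 | step 6 | 19-(tert-butyldimethylsilyloxy)-9α,11-epoxy-8-methoxy-12,13,14,15,16,17-hexanorlabd-7-en-6-one | C[C@]12CCC[C@](C)(CO[Si](C)(C)C(C)(C)C)[C@@H]1C(=O)C=C(OC)[C@]26CO6
F6 | step 10 | dimethylphenylsilyl ketene acetal of the 12,13-dihydro derivative of 19 (C13=C16 enol ether) | C[C@]12CCC[C@](C)(C(=O)O3)[C@@H]1[C@H]3CC(=O)[C@]2(O)CCC4=C(O[Si](C)(C)c5ccccc5)OCC4
F7 | step 10 | (13RS)-13-bromo-9α-hydroxy-8-oxo-17-norlabdane-19,6β:16,15-diolide (C13 epimer mixture) | C[C@]12CCC[C@](C)(C(=O)O3)[C@@H]1[C@H]3CC(=O)[C@]2(O)CCC4(Br)CCOC4=O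
F8 | step 10 | (13S)-9α,13-epoxy-8-oxo-17-norlabdane-19,6β:16,15-diolide (13-epi-20) | C[C@]12CCC[C@](C)(C(=O)O3)[C@@H]1[C@H]3CC(=O)[C@]25CC[C@@]4(CCOC4=O)O5
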